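## Retrosynthetic overview

1. Target 24 ⇐ diol 23 (two O-benzyl groups) ⇐ syn-hydroxy ester 22 ⇐ keto ester 21, which is cut at the C8''–O4' aryl ether bond into furofuran phenol 16 and diazo keto ester 20 (carbenoid O–H insertion).
2. 16 ⇐ ring B closed at C7'–O from dithiane alcohol 13, with hydride delivered to the exo face (endo syringyl).
3. 13 ⇐ ring A closed at C7–O by benzylic cycloetherification of triol 12 (exo guaiacyl).
4. 12 ⇐ tandem conjugate addition–aldol of dithiane 7, butenolide 4 (source of absolute configuration) and aldehyde 8.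
5. Ring order: butenolide template (sacrificed), then ring A, then ring B; the glycerol chain is attached last.

Assumption: lignan locants are used (C7–C9 guaiacyl half, C7'–C9' syringyl half, C7''–C9'' glycerol chain), and the aldol carbinol carbon of 11 and 12 is carried as an epimer mixture because step 6 re-sets it.

## Route

Step 1
Reactants: 1 furfural
Product: 2 5-hydroxyfuran-2(5H)-one (racemic)
Conditions: O2, hν (visible), methylene blue (cat.), MeOH, rt
Reagents that add atoms: oxygen, O=O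
Why: Singlet-oxygen [4+2] photooxygenation of the furan and methanolysis of the endoperoxide excise the formyl carbon and leave the hydroxybutenolide; no stereocentre has to be controlled.

Step 2
Reactants: 2 5-hydroxyfuran-2(5H)-one; 3 (+)-menthol
Product: 4 (5S)-5-[(1S,2R,5S)-menthyloxy]furan-2(5H)-one
Conditions: CSA (cat.), benzene, reflux (Dean–Stark); crystallisation from petroleum ether, mother liquor re-equilibrated with acid and recrystallised
Reagents that add atoms: none
Why: Acid-catalysed acetalisation gives both C5 epimers, which interconvert under acid, and the (5S) epimer of the (+)-menthyl series crystallises (mirror image of the established (5R)-l-menthyloxy case), so crystallisation-induced epimerisation sets C5.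

Step 3
Reactants: 5 syringaldehyde
Product: 6 4-(1,3-dithian-2-yl)-2,6-dimethoxyphenol
Conditions: HS(CH2)3SH, BF3·OEt2 (cat.), CH2Cl2, 0 °C to rt
Reagents that add atoms: propane-1,3-dithiol, SCCCS
Why: Lewis-acid dithioacetalisation turns the aldehyde into a Corey–Seebach acyl-anion precursor that tolerates the free phenol.

Step 4
Reactants: 6 4-(1,3-dithian-2-yl)-2,6-dimethoxyphenol
Product: 7 [4-(1,3-dithian-2-yl)-2,6-dimethoxyphenoxy]triisopropylsilane
Conditions: TIPSCl, imidazole, DMF, 40 °C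
Reagents that add atoms: chlorotriisopropylsilane, CC(C)[Si](Cl)(C(C)C)C(C)C
Why: Silylation of the phenol gives a TIPS ether that survives n-BuLi, LiAlH4 and mild acid and is orthogonal to the benzyl ethers.

Step 5
Reactants: 7 TIPS-protected syringyl dithiane; 4 (5S)-menthyloxybutenolide; 8 4-benzyloxy-3-methoxybenzaldehyde
Product: 11 (3R,4S,5S)-3-[(4-benzyloxy-3-methoxyphenyl)(hydroxy)methyl]-4-{2-[3,5-dimethoxy-4-(triisopropylsilyloxy)phenyl]-1,3-dithian-2-yl}-5-[(1S,2R,5S)-menthyloxy]dihydrofuran-2(3H)-one (carbinol epimers), via lithiated dithiane 9 (not isolated), via lithium enolate 10 (not isolated)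
Conditions: n-BuLi, THF, −78 to −30 °C; 4, −90 °C; 8, −78 °C; NH4Cl (aq)
Reagents that add atoms: none
Why: Tandem conjugate addition–aldol on a γ-alkoxybutenolide: the dithiane anion adds to C4 anti to the menthyloxy group (sets C8'), and the enolate takes the aldehyde trans to the new C4 substituent (sets C8).

Step 6
Reactants: 11 tandem adduct
Product: 13 [(2R,3S,4S)-2-(4-benzyloxy-3-methoxyphenyl)-4-{2-[3,5-dimethoxy-4-(triisopropylsilyloxy)phenyl]-1,3-dithian-2-yl}tetrahydrofuran-3-yl]methanol, via triol 12 (not isolated)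
Conditions: LiAlH4, THF, 0 °C to rt; H2O/NaOH work-up; then CSA (5 mol %), CH2Cl2, 0 °C to rt
Reagents that add atoms: none
Why: LiAlH4 reduces the lactone carbonyl and the acetal carbon to the two CH2OH groups with loss of menthol, and mild acid ionises the p-benzyloxybenzylic alcohol so that the C9' hydroxyl closes ring A by SN1 cycloetherification (5-exo C–O bond formation), both carbinol epimers converging on the 2,3-trans aryl-exo isomer (C7 R).

Step 7
Reactants: 13 dithiane alcohol
Product: 15 (1R,3aS,4S,6aS)-1-(4-benzyloxy-3-methoxyphenyl)-4-[3,5-dimethoxy-4-(triisopropylsilyloxy)phenyl]tetrahydro-1H,3H-furo[3,4-c]furan, via cyclic S,O-ketal 14 (not isolated)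
Conditions: MeOTf (3 equiv), 2,6-di-tert-butyl-4-methylpyridine (3 equiv), Et3SiH (5 equiv), 4 Å MS, CH2Cl2, −20 °C to rt; NaHCO3 (aq) work-up
Reagents that add atoms: none
Why: Proposed new method: one-pot alkylative desulfurative reductive cycloetherification, in which S-methylation opens the dithiane to an aryl thionium ion, the cis-disposed C9 hydroxyl traps it faster than silane can reduce it and closes ring B as an S,O-ketal, a second S-methylation expels MeS(CH2)3SMe to give the aryl oxocarbenium ion of the cis-fused bicycle, and Et3SiH delivers hydride to its convex (exo) face so that C7' is S with the syringyl group endo, the hindered pyridine buffering the acid that would epimerise the product; the closest known reactions are alkylative dithiane hydrolysis and the Et3SiH/Lewis-acid reduction of cyclic hemiketals (C-glycoside-type ionic hydrogenation).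

Step 8
Reactants: 15 furofuran TIPS ether
Product: 16 4-[(1S,3aS,4R,6aS)-4-(4-benzyloxy-3-methoxyphenyl)tetrahydro-1H,3H-furo[3,4-c]furan-1-yl]-2,6-dimethoxyphenol
Conditions: TBAF, THF, 0 °C; NH4Cl (aq)
Reagents that add atoms: none
Why: Fluoride desilylation frees only the syringyl phenol (the guaiacyl oxygen stays benzylated), and at 0 °C the phenoxide does not open the benzylic ether, so C7' is kept.

Step 9
Reactants: 17 4-benzyloxy-3,5-dimethoxybenzaldehyde; 18 ethyl diazoacetate
Product: 20 ethyl 3-(4-benzyloxy-3,5-dimethoxyphenyl)-2-diazo-3-oxopropanoate, via diazo aldol adduct 19 (not isolated)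
Conditions: DBU (0.2 equiv), DMSO, rt; then IBX, rt
Reagents that add atoms: none
Why: DBU-catalysed aldol-type addition of ethyl diazoacetate to the aldehyde followed by in situ IBX oxidation of the benzylic alcohol gives the acceptor/acceptor diazo compound in one pot; no stereocentre remains.

Step 10
Reactants: 16 furofuran phenol; 20 diazo keto ester
Product: 21 ethyl 3-(4-benzyloxy-3,5-dimethoxyphenyl)-2-{4-[(1S,3aS,4R,6aS)-4-(4-benzyloxy-3-methoxyphenyl)tetrahydro-1H,3H-furo[3,4-c]furan-1-yl]-2,6-dimethoxyphenoxy}-3-oxopropanoate (C2 epimers)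
Conditions: Rh2(OAc)4 (2 mol %), CH2Cl2, 40 °C, slow addition of 20
Reagents that add atoms: none
Why: Rhodium-carbenoid O–H insertion: the electrophilic carbenoid is captured by the only free hydroxyl (the hindered but exposed syringyl phenol oxygen) to give an oxonium ylide and, after proton shift, the C8''–O4' bond; C8'' is configurationally labile here and is fixed in step 11.

Step 11
Reactants: 21 α-aryloxy β-keto ester
Product: 22 ethyl (2S,3R)-3-(4-benzyloxy-3,5-dimethoxyphenyl)-2-{4-[(1S,3aS,4R,6aS)-4-(4-benzyloxy-3-methoxyphenyl)tetrahydro-1H,3H-furo[3,4-c]furan-1-yl]-2,6-dimethoxyphenoxy}-3-hydroxypropanoate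
Conditions: RuCl(p-cymene)[(S,S)-TsDPEN] (2 mol %), HCO2H/Et3N (5:2), CH2Cl2, 35 °C
Reagents that add atoms: none
Why: Noyori–Ikariya asymmetric transfer hydrogenation with dynamic kinetic resolution: the acidic C8'' proton lets the two epimers interconvert while the (S,S) catalyst delivers hydride to one face of the aryl ketone (C7'' R) of the faster-reacting epimer, giving the syn (threo) 2S,3R hydroxy ester as established for α-alkoxy β-keto esters.

Step 12
Reactants: 22 syn-hydroxy ester
Product: 23 (1R,2R)-1-(4-benzyloxy-3,5-dimethoxyphenyl)-2-{4-[(1S,3aS,4R,6aS)-4-(4-benzyloxy-3-methoxyphenyl)tetrahydro-1H,3H-furo[3,4-c]furan-1-yl]-2,6-dimethoxyphenoxy}propane-1,3-diol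
Conditions: LiBH4, THF/MeOH, 0 °C to rt; NH4Cl (aq)
Reagents that add atoms: none
Why: Hydride reduction of the ester (the only reducible group) to the primary alcohol leaves both stereocentres untouched; C8'' becomes R only through the CIP priority change.

Step 13
Reactants: 23 bis(benzyl ether) diol
Product: 24 target CNP0317965.1
Conditions: H2 (1 atm), 10% Pd/C, EtOAc/MeOH, rt
Reagents that add atoms: none
Why: Catalytic hydrogenolysis of the two aryl benzyl ethers under neutral conditions, stopped after two equivalents of H2, keeps the benzylic C–O bonds of the furofuran and the C7'' alcohol.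

## Compound list

1 | furfural | O=Cc1ccco1 | starting material
2 | 5-hydroxyfuran-2(5H)-one (racemic) | OC1OC(=O)C=C1 | intermediate
3 | (+)-menthol, (1S,2R,5S)-2-isopropyl-5-methylcyclohexan-1-ol | C[C@H]1CC[C@@H]([C@H](C1)O)C(C)C | starting material
4 | (5S)-5-[(1S,2R,5S)-menthyloxy]furan-2(5H)-one | O=C1O[C@H](O[C@H]2C[C@@H](C)CC[C@@H]2C(C)C)C=C1 | intermediate
5 | syringaldehyde (4-hydroxy-3,5-dimethoxybenzaldehyde) | COc1cc(C=O)cc(OC)c1O | starting material
6 | 4-(1,3-dithian-2-yl)-2,6-dimethoxyphenol | COc1cc(C2SCCCS2)cc(OC)c1O | intermediate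
7 | [4-(1,3-dithian-2-yl)-2,6-dimethoxyphenoxy]triisopropylsilane | COc1cc(C2SCCCS2)cc(OC)c1O[Si](C(C)C)(C(C)C)C(C)C | intermediate
8 | 4-benzyloxy-3-methoxybenzaldehyde (O-benzylvanillin) | COc1cc(C=O)ccc1OCc1ccccc1 | starting material
9 | 2-lithio derivative of 7 (not isolated) | [Li]C1(SCCCS1)c1cc(OC)c(O[Si](C(C)C)(C(C)C)C(C)C)c(OC)c1 | intermediate
10 | lithium (4S,5S)-4-(2-aryl-1,3-dithian-2-yl)-5-menthyloxy-4,5-dihydrofuran-2-olate (not isolated) | [Li]OC1O[C@H](O[C@H]2C[C@@H](C)CC[C@@H]2C(C)C)[C@@H](C2(SCCCS2)c2cc(OC)c(O[Si](C(C)C)(C(C)C)C(C)C)c(OC)c2)C=1 | intermediate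
11 | (3R,4S,5S)-3-[(4-benzyloxy-3-methoxyphenyl)(hydroxy)methyl]-4-{2-[3,5-dimethoxy-4-(triisopropylsilyloxy)phenyl]-1,3-dithian-2-yl}-5-[(1S,2R,5S)-menthyloxy]dihydrofuran-2(3H)-one, carbinol carbon as epimer mixture | O=C1O[C@H](O[C@H]2C[C@@H](C)CC[C@@H]2C(C)C)[C@@H](C2(SCCCS2)c2cc(OC)c(O[Si](C(C)C)(C(C)C)C(C)C)c(OC)c2)[C@@H]1C(O)c1ccc(OCc2ccccc2)c(OC)c1 | intermediate
12 | (2S,3S)-2-[(4-benzyloxy-3-methoxyphenyl)(hydroxy)methyl]-3-{2-[3,5-dimethoxy-4-(triisopropylsilyloxy)phenyl]-1,3-dithian-2-yl}butane-1,4-diol, carbinol carbon as epimer mixture (not isolated) | OC[C@@H](C(O)c1ccc(OCc2ccccc2)c(OC)c1)[C@@H](CO)C1(SCCCS1)c1cc(OC)c(O[Si](C(C)C)(C(C)C)C(C)C)c(OC)c1 | intermediate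
13 | [(2R,3S,4S)-2-(4-benzyloxy-3-methoxyphenyl)-4-{2-[3,5-dimethoxy-4-(triisopropylsilyloxy)phenyl]-1,3-dithian-2-yl}tetrahydrofuran-3-yl]methanol | COc1cc([C@@H]2OC[C@@H](C3(SCCCS3)c3cc(OC)c(O[Si](C(C)C)(C(C)C)C(C)C)c(OC)c3)[C@H]2CO)ccc1OCc1ccccc1 | intermediate
14 | cis-fused bicyclic S,O-ketal: the furofuran of 15 carrying a 3-(methylthio)propylthio group on C7', ketal carbon as epimer mixture (not isolated) | COc1cc([C@@H]2OC[C@@H]3[C@H]2COC3(SCCCSC)c2cc(OC)c(O[Si](C(C)C)(C(C)C)C(C)C)c(OC)c2)ccc1OCc1ccccc1 | intermediate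
15 | (1R,3aS,4S,6aS)-1-(4-benzyloxy-3-methoxyphenyl)-4-[3,5-dimethoxy-4-(triisopropylsilyloxy)phenyl]tetrahydro-1H,3H-furo[3,4-c]furan (7R,8S,7'S,8'S; guaiacyl exo, syringyl endo) | COc1cc([C@@H]2OC[C@@H]3[C@H]2CO[C@@H]3c2cc(OC)c(O[Si](C(C)C)(C(C)C)C(C)C)c(OC)c2)ccc1OCc1ccccc1 | intermediate
16 | 4-[(1S,3aS,4R,6aS)-4-(4-benzyloxy-3-methoxyphenyl)tetrahydro-1H,3H-furo[3,4-c]furan-1-yl]-2,6-dimethoxyphenol | COc1cc([C@@H]2OC[C@@H]3[C@H]2CO[C@@H]3c2cc(OC)c(O)c(OC)c2)ccc1OCc1ccccc1 | intermediate
17 | 4-benzyloxy-3,5-dimethoxybenzaldehyde | COc1cc(C=O)cc(OC)c1OCc1ccccc1 | starting material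
18 | ethyl diazoacetate | CCOC(=O)C=[N+]=[N-] | starting material
19 | ethyl 3-(4-benzyloxy-3,5-dimethoxyphenyl)-2-diazo-3-hydroxypropanoate, racemic (not isolated) | CCOC(=O)C(=[N+]=[N-])C(O)c1cc(OC)c(OCc2ccccc2)c(OC)c1 | intermediate
20 | ethyl 3-(4-benzyloxy-3,5-dimethoxyphenyl)-2-diazo-3-oxopropanoate | CCOC(=O)C(=[N+]=[N-])C(=O)c1cc(OC)c(OCc2ccccc2)c(OC)c1 | intermediate
21 | ethyl 3-(4-benzyloxy-3,5-dimethoxyphenyl)-2-(furofuranyl-2,6-dimethoxyphenoxy)-3-oxopropanoate, C2 as labile epimer mixture | COc1cc([C@@H]2OC[C@@H]3[C@H]2CO[C@@H]3c2cc(OC)c(OC(C(=O)OCC)C(=O)c3cc(OC)c(OCc4ccccc4)c(OC)c3)c(OC)c2)ccc1OCc1ccccc1 | intermediate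
22 | ethyl (2S,3R)-3-(4-benzyloxy-3,5-dimethoxyphenyl)-2-(furofuranyl-2,6-dimethoxyphenoxy)-3-hydroxypropanoate (syn, threo) | COc1cc([C@@H]2OC[C@@H]3[C@H]2CO[C@@H]3c2cc(OC)c(O[C@H](C(=O)OCC)[C@H](O)c3cc(OC)c(OCc4ccccc4)c(OC)c3)c(OC)c2)ccc1OCc1ccccc1 | intermediate
23 | (1R,2R)-1-(4-benzyloxy-3,5-dimethoxyphenyl)-2-(furofuranyl-2,6-dimethoxyphenoxy)propane-1,3-diol, guaiacyl oxygen benzylated | COc1cc([C@@H]2OC[C@@H]3[C@H]2CO[C@@H]3c2cc(OC)c(O[C@H](CO)[C@H](O)c3cc(OC)c(OCc4ccccc4)c(OC)c3)c(OC)c2)ccc1OCc1ccccc1 | intermediate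
24 | CNP0317965.1: (7''R,8''R)-threo-syringylglycerol 8''-O-4' ether of the (7R,8S,7'S,8'S)-furofuran with exo guaiacyl and endo syringyl groups | COc1cc([C@@H]2OC[C@@H]3[C@H]2CO[C@@H]3c2cc(OC)c(O[C@H](CO)[C@H](O)c3cc(OC)c(O)c(OC)c3)c(OC)c2)ccc1O | target

## Step count and risk

Total steps: 13. Longest linear sequence: 10 steps (5 → 24 through steps 3–8 and 10–13; the furfural branch through steps 1, 2, 5–8, 10–13 is equally long).

Three steps most likely to fail:

Step 7 (the proposed new reaction). The thionium ion may be reduced by the silane before the hydroxyl traps it, or the S,O-ketal may not ionise. The fallback uses known chemistry and sets out from 13: alkylative dithiane hydrolysis (MeI, CaCO3, MeCN/H2O, 45 °C) gives the keto alcohol, which closes spontaneously to the bicyclic hemiketal F1. Reduction of this hemiketal with Et3SiH and BF3·OEt2 in CH2Cl2 at −78 °C delivers hydride to the exo face, and the route is rejoined at 15.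

Step 10 (O–H insertion into a hindered phenol in a substrate with several electron-rich arenes). If arene attack or Wolff rearrangement competes, the fallback sets out from 17 and 18: SnCl2-catalysed Roskamp homologation gives the β-keto ester F2, and bromination with NBS/NH4OAc gives the α-bromo β-keto ester F3. Classical SN2 O-alkylation of phenol 16 with this bromide (K2CO3, acetone) comes back to the route at 21.

Step 11 (syn selectivity of the dynamic kinetic reduction with a very bulky aryloxy group). If the diastereomer ratio is poor, the fallback sets out from 16 and replaces catalyst control by auxiliary control. O-alkylation with (S)-4-benzyl-3-(bromoacetyl)oxazolidin-2-one (K2CO3, acetone) gives the aryloxyacetyl imide F4. An Evans syn-glycolate aldol (Bu2BOTf, i-Pr2NEt, CH2Cl2, −78 °C, then aldehyde 17) gives the syn-aldol adduct F5 with both centres set as 2S,3R. LiBH4 in THF/H2O removes the auxiliary reductively and comes back to the route at 23, bypassing 20–22.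

## Further compounds

F1 | step 7 | cis-fused bicyclic hemiketal of the C7' ketone (anomer mixture), 1-hydroxy analogue of 15 | COc1cc([C@@H]2OC[C@@H]3[C@H]2COC3(O)c2cc(OC)c(O[Si](C(C)C)(C(C)C)C(C)C)c(OC)c2)ccc1OCc1ccccc1
F2 | step 10 | ethyl 3-(4-benzyloxy-3,5-dimethoxyphenyl)-3-oxopropanoate | CCOC(=O)CC(=O)c1cc(OC)c(OCc2ccccc2)c(OC)c1
F3 | step 10 | ethyl 2-bromo-3-(4-benzyloxy-3,5-dimethoxyphenyl)-3-oxopropanoate | CCOC(=O)C(Br)C(=O)c1cc(OC)c(OCc2ccccc2)c(OC)c1
F4 | step 11 | (S)-4-benzyl-3-[(furofuranyl-2,6-dimethoxyphenoxy)acetyl]oxazolidin-2-one | COc1cc([C@@H]2OC[C@@H]3[C@H]2CO[C@@H]3c2cc(OC)c(OCC(=O)N3[C@@H](Cc4ccccc4)COC3=O)c(OC)c2)ccc1OCc1ccccc1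
F5 | step 11 | (S)-4-benzyl-3-[(2S,3R)-3-(4-benzyloxy-3,5-dimethoxyphenyl)-2-(furofuranyl-2,6-dimethoxyphenoxy)-3-hydroxypropanoyl]oxazolidin-2-one | COc1cc([C@@H]2OC[C@@H]3[C@H]2CO[C@@H]3c2cc(OC)c(O[C@H](C(=O)N3[C@@H](Cc4ccccc4)COC3=O)[C@H](O)c3cc(OC)c(OCc4ccccc4)c(OC)c3)c(OC)c2)ccc1OCc1ccccc1
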